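(The earlier runs and the new flask were computed from invented constants; noise was put on by code.)

Which species holds the largest share of the charged substrate in the flask at 2.5 min, and how large is that share?

| setting | zeta | epsilon | flask |
|---|---|---|---|
| substrate | 38 mM | 76 mM | 38 mM |
| coupling partner | 1.2 equiv (in portions, 4) | 1.2 equiv (in portions, 4) | 1.20 equiv (in portions, 4) |
| transfer agent | 1.9 mM | 1.9 mM | 1.90 mM |
| initiator | 8.1 mol% | 8.1 mol% | 8.1 mol% |
| remark | the very flask that is asked about, followed so far; portions every 40 s | run made earlier; portions every 40 s | the portions of coupling partner follow each other after 40 s, the first at the start |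
| time |  |  | 2.5 min |

| run | time / s | target / % | first chain carrier / % | side product / % | isomer of the product / % | substrate / % |
|---|---|---|---|---|---|---|
| zeta | 10.0 | 0.4 | 0 | 3.0 | 1.0 | 98.7 |
| zeta | 20.0 | 1.5 | 0 | 3.8 | 2.3 | 95.6 |
| zeta | 30.0 | 1.9 | 0 | 5.0 | 2.4 | 91.6 |
| epsilon | 10.0 | 2.0 | 0.8 | 1.9 | 1.6 | 96.1 |
| epsilon | 20.0 | 6.4 | 0 | 2.9 | 3.2 | 87.7 |
| epsilon | 40.0 | 9.3 | 0.9 | 4.4 | 11.0 | 77.0 |
| epsilon | 60.0 | 15.7 | 0.5 | 3.0 | 22.8 | 55.5 |
| epsilon | 80.0 | 16.5 | 0.7 | 3.6 | 28.9 | 44.3 |
| epsilon | 120 | 25.2 | 0 | 4.4 | 49.0 | 16.2 |

(scatter of a reading: 1 percentage point)

- the largest share of what was charged as substrate, at 2.5 min belongs to (first chain carrier / substrate / isomer of the product / side product / target)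
- the largest share itself, whichever of these holds it, in percent of the substrate charged

- the numbers in the tables scatter by 1 percentage point (one standard deviation)

We start by counting turnovers. In zeta, which is this flask followed so far, the side product reads 5.0% at 30.0 s. That matches the transfer agent charged, c(transfer agent)/c(substrate) = 5.00%, so we take one side product per transfer agent and read that time as the end of an induction period. Each transfer agent then costs one radical, and the initiator must pay that debt. We therefore define the radical budget, the radicals that the initiator charge can deliver per transfer agent charged, 2c(initiator)/c(transfer agent), assuming two radicals per initiator. Here it is 3.24, above one, so the debt can be paid.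

Epsilon shows the pace afterwards: from 20.0 s, when its side product reads 2.9% against 2.50% of transfer agent charged, it loses 72 percentage points of substrate in 100 s. Zeta has the same equivalents and loading at half the substrate concentration, and we assume that it keeps this percentage pace from 30.0 s, although its readings stop too early to test this. That leaves 5.80% of substrate at 2.5 min. Epsilon's readings at 120 s put 66.0% of target plus isomer in the isomer and leave 5.20% of the charge unaccounted for. Taking that gap over, with side product at 5.00%, we commit to the isomer of the product at 55.5%.

The forecast names substrate at 50%, holding that “zeta at time t should look like epsilon at about t/2”. The flask gives isomer of the product at 54.3%, with substrate at 5.70%.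

    initiator → 2 initiating radical (k = 0.0110 s⁻¹)
    substrate + initiating radical → capped initiator + first chain carrier (k = 4.70 × 10⁵ M⁻¹ s⁻¹)
    coupling partner + first chain carrier → target + second chain carrier (k = 5300 M⁻¹ s⁻¹)
    substrate + second chain carrier → released group + first chain carrier (k = 14000 M⁻¹ s⁻¹)
    transfer agent + first chain carrier → side product + idle radical (kL = 99000 M⁻¹ s⁻¹)
    2 idle radical → ended radicals (k = 1.00 × 10⁸ M⁻¹ s⁻¹)
    2 first chain carrier → ended chains (k = 1.20 × 10⁶ M⁻¹ s⁻¹)
    target ⇌ isomer of the product (K = 2.30, k = 0.110 s⁻¹)

With its budget of 3.24, the flask holds 0% of its transfer agent at 2.50 min and 4.97 mM of capped initiator. A neighbouring flask charged with 2 mol% of initiator has a budget of 0.800, below one: its initiator can deliver 1.52 mM of radicals against 1.90 mM of transfer agent. At 2.50 min that neighbour still holds 35.5% of its transfer agent, with 1.23 mM of capped initiator, 1.23% of target, 2.39% of isomer of the product and 93.1% of substrate.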